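## Retrosynthetic overview
1. Target ⇒ bis-ester, by hydrolysis of three acetonides and two glycol cleavages. Each 1,5-dialdehyde arm is stored as a cis-cyclopentane-1,2-diol acetonide and the free 1,3-diol as a dioxane.
2. Bis-ester ⇒ core diol plus two equivalents of a single acid, joined in one double Mitsunobu esterification with inversion at the ring carbinol.
3. Core diol ⇒ cyclopentanone ⇒ (Nef) nitrocyclopentane. The carbinol carbon enters as a nitronate, that is, as an acyl anion equivalent.
4. Key bond C(carbinol)–C(methyl-bearing): nitronate carbon plus the β-carbon of crotonaldehyde, two natural acceptor sites. An aminocatalytic Michael/Michael cascade makes this bond, closes ring A and sets three ring stereocentres. The precursor comes from acrolein, NaNO2 and dimethyl malonate.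
5. Acid ⇒ D-ribose-derived cyclopentenone acetonide, by reductive alkylation and ethylidenation. Ring order: ring A in step 3, dioxane ring B in step 5. The carbocycles of the acid are bought in and are opened last.

Assumption: the D-ribose-derived cyclopentenone acetonide is taken as a purchasable catalogue compound. The nitro-bearing carbon is drawn as its more stable epimer, and its configuration is erased by the Nef step.

## Route

Step 1
Reactants: 1 acrolein
Product: 2 3-nitropropanal
Conditions: NaNO2, AcOH, THF/H2O, 0 °C
Reagents that add atoms: sodium nitrite [Na+].[O-]N=O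
Why: Michael (conjugate) addition of nitrite through nitrogen to acrolein, with AcOH protonating the enolate; no stereocentre is formed.

Step 2
Reactants: 2 3-nitropropanal; 3 dimethyl malonate
Product: 4 dimethyl 2-(3-nitropropylidene)malonate
Conditions: TiCl4 (2 equiv), pyridine (4 equiv), THF/CH2Cl2, 0 °C → rt
Reagents that add atoms: none
Why: Knoevenagel condensation in its TiCl4/pyridine form, where the Lewis acid activates the aldehyde and takes up the water while the weak base spares the acidic O2N–CH2 and the base-labile β-nitro aldehyde; the acceptor is symmetric, so no alkene geometry arises.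

Step 3 (key step)
Reactants: 4 dimethyl 2-(3-nitropropylidene)malonate; 5 (E)-crotonaldehyde
Product: 7 dimethyl 2-[(1R,2S,3R,4R)-2-formyl-3-methyl-4-nitrocyclopentyl]malonate, via open-chain nitro aldehyde 6 (not isolated)
Conditions: (S)-2-[diphenyl(trimethylsilyloxy)methyl]pyrrolidine (20 mol %), PhCO2H (20 mol %), 5 (1.5 equiv), MeOH, 0 °C → rt
Reagents that add atoms: none
Why: Proposed new method: iminium/enamine double Michael cascade in which the nitronate carbon of 4, an acyl anion equivalent because it later becomes the C=O/C–O carbon, attacks the β-carbon of the crotonaldehyde iminium ion (two centres that are both acceptors in normal polarity) on the face left open by the CPh2(OSiMe3) group, fixing C3 as R; the enamine form of 6 then closes 5-exo-trig on the alkylidene malonate from the same open face, placing CHO trans to CH3 (C2 S) and the malonyl group trans to CHO (C1 R, also the thermodynamic all-trans array because C2 stays epimerisable), while the nitro carbon equilibrates to the trans epimer and is erased in step 6; the iminium ion is many orders of magnitude more electrophilic than the alkylidene malonate, so self-addition of 4 should not compete; the closest known reactions are the diarylprolinol silyl ether-catalysed Michael addition of nitroalkanes to enals and the malonate-initiated double Michael synthesis of cyclopentanecarbaldehydes.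

Step 4
Reactants: 7 cascade product
Product: 8 2-[(1R,2S,3R,4R)-2-(hydroxymethyl)-3-methyl-4-nitrocyclopentyl]propane-1,3-diol
Conditions: LiBH4 (4 equiv), THF/MeOH, 0 °C → rt
Reagents that add atoms: none
Why: Chemoselective borohydride reduction, since LiBH4 reduces the aldehyde and both esters but not an aliphatic nitro group; the ring stereocentres are untouched and C2 is no longer epimerisable once the aldehyde is gone.

Step 5
Reactants: 8 nitro triol
Product: 9 [(1S,2R,3R,5R)-5-(2,2-dimethyl-1,3-dioxan-5-yl)-2-methyl-3-nitrocyclopentyl]methanol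
Conditions: Me2C(OMe)2, PPTS (cat.), acetone, rt
Reagents that add atoms: 2,2-dimethoxypropane COC(C)(C)OC
Why: Acid-catalysed transacetalisation; only the 1,3-diol can close an unstrained six-membered dioxane (ring B), so the ring CH2OH stays free.

Step 6
Reactants: 9 nitro acetonide
Product: 11 (2R,3S,4R)-4-(2,2-dimethyl-1,3-dioxan-5-yl)-3-(hydroxymethyl)-2-methylcyclopentan-1-one, via potassium nitronate 10 (not isolated)
Conditions: K2CO3, 30 % aq. H2O2, MeOH, 0 °C → rt
Reagents that add atoms: hydrogen peroxide OO
Why: Oxidative Nef reaction, in which the nitronate C=N bond is oxidised to C=O under basic conditions that leave the acetonide and the primary alcohol alone; the α-methyl centre remains in its more stable trans arrangement.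

Step 7
Reactants: 11 hydroxy ketone
Product: 12 (1S,2R,3S,4R)-4-(2,2-dimethyl-1,3-dioxan-5-yl)-3-(hydroxymethyl)-2-methylcyclopentan-1-ol
Conditions: LiBH(s-Bu)3 (2.5 equiv), THF, −78 °C; H2O quench
Reagents that add atoms: none
Why: Sterically controlled ketone reduction, where the bulky hydride enters anti to the adjacent methyl and the C4 dioxanyl group and gives the alcohol cis to CH3 (C1 S); this is the same sense as in reductions of 2,3,4-trisubstituted cyclopentanones of the prostaglandin E type.

Step 8
Reactants: 13 (3aR,6aR)-2,2-dimethyl-3a,6a-dihydro-4H-cyclopenta[d][1,3]dioxol-4-one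
Product: 15 methyl 2-[(3aR,5S,6aR)-2,2-dimethyl-4-oxotetrahydro-3aH-cyclopenta[d][1,3]dioxol-5-yl]acetate, via lithium enolate 14 (not isolated)
Conditions: LiBH(s-Bu)3 (1.05 equiv), THF, −78 °C; then BrCH2CO2Me, DMPU, −78 → −20 °C
Reagents that add atoms: methyl bromoacetate COC(=O)CBr
Why: Conjugate reduction followed by enolate alkylation (reductive alkylation); 1,4-hydride addition gives the enolate only on the side away from the alkoxy carbons, so no β-elimination occurs, and the electrophile enters on the convex face anti to the acetonide, setting C5 as S.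

Step 9
Reactants: 15 keto ester
Product: 17 2-[(3aS,4E,5S,6aR)-4-ethylidene-2,2-dimethyltetrahydro-3aH-cyclopenta[d][1,3]dioxol-5-yl]acetic acid, via ethylidene methyl ester 16 (not isolated)
Conditions: EtPPh3Br, KOtBu, THF, −78 °C → rt; then LiOH, H2O/MeOH, rt; 1 M HCl to pH 4, 0 °C; E isomer separated by chromatography
Reagents that add atoms: ethyltriphenylphosphonium bromide CC[P+](c1ccccc1)(c1ccccc1)c1ccccc1.[Br-]; lithium hydroxide [Li+].[OH-]
Why: Wittig olefination followed by ester saponification in the same flask; no stereocentre is made, C5 already sits in its more stable exo position so transient enolisation is harmless, and the E alkene (CH3 syn to C5) is the isomer that maps onto the E-enal.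

Step 10
Reactants: 12 core diol; 17 acid (2.6 equiv)
Product: 18 bis-ester [(1S,2R,3R,5R)-5-(2,2-dimethyl-1,3-dioxan-5-yl)-2-methyl-3-(acyloxy)cyclopentyl]methyl ester, both acyl groups being the acyl residue of 17
Conditions: PPh3 (3 equiv), DIAD (3 equiv), toluene/THF, 0 °C → rt
Reagents that add atoms: none
Why: Double Mitsunobu esterification, in which the primary alcohol is acylated without stereochemical consequence and the secondary carbinol reacts by SN2 with clean inversion (S → R), placing the acyloxy group trans to CH3; this parallels the inversions known at C9 of prostaglandin F derivatives.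

Step 11
Reactants: 18 bis-ester
Product: 20 target CNP0313563.1, via hexaol 19 (not isolated)
Conditions: 1 M aq. HCl/THF (1:1), rt; then NaIO4 (2.4 equiv) added to the same flask, 0 °C
Reagents that add atoms: none
Why: Acetal hydrolysis followed by Malaprade glycol cleavage; the two cis-1,2-diols are cut to the four aldehydes while the 1,3-diol, the esters and the trisubstituted alkenes are inert to periodate, and no stereocentre or alkene geometry is touched.

## Compound list
1 | acrolein | C=CC=O | starting material
2 | 3-nitropropanal | O=CCC[N+](=O)[O-] | intermediate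
3 | dimethyl malonate | COC(=O)CC(=O)OC | starting material
4 | dimethyl 2-(3-nitropropylidene)malonate | COC(=O)C(=CCC[N+](=O)[O-])C(=O)OC | intermediate
5 | (E)-crotonaldehyde | C/C=C/C=O | starting material
6 | dimethyl 2-[(5R)-5-methyl-4-nitro-7-oxoheptylidene]malonate (C4 epimers, present as the catalyst enamine) | COC(=O)C(=CCC([N+](=O)[O-])[C@H](C)CC=O)C(=O)OC | intermediate
7 | dimethyl 2-[(1R,2S,3R,4R)-2-formyl-3-methyl-4-nitrocyclopentyl]malonate | O=C[C@@H]1[C@@H](C)[C@H]([N+](=O)[O-])C[C@H]1C(C(=O)OC)C(=O)OC | intermediate
8 | 2-[(1R,2S,3R,4R)-2-(hydroxymethyl)-3-methyl-4-nitrocyclopentyl]propane-1,3-diol | OC[C@@H]1[C@@H](C)[C@H]([N+](=O)[O-])C[C@H]1C(CO)CO | intermediate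
9 | [(1S,2R,3R,5R)-5-(2,2-dimethyl-1,3-dioxan-5-yl)-2-methyl-3-nitrocyclopentyl]methanol | OC[C@@H]1[C@@H](C)[C@H]([N+](=O)[O-])C[C@H]1C2COC(C)(C)OC2 | intermediate
10 | potassium nitronate of 9 | [K+].OC[C@@H]1[C@@H](C)C(=[N+]([O-])[O-])C[C@H]1C2COC(C)(C)OC2 | intermediate
11 | (2R,3S,4R)-4-(2,2-dimethyl-1,3-dioxan-5-yl)-3-(hydroxymethyl)-2-methylcyclopentan-1-one | OC[C@@H]1[C@@H](C)C(=O)C[C@H]1C2COC(C)(C)OC2 | intermediate
12 | (1S,2R,3S,4R)-4-(2,2-dimethyl-1,3-dioxan-5-yl)-3-(hydroxymethyl)-2-methylcyclopentan-1-ol | OC[C@@H]1[C@@H](C)[C@@H](O)C[C@H]1C2COC(C)(C)OC2 | intermediate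
13 | (3aR,6aR)-2,2-dimethyl-3a,6a-dihydro-4H-cyclopenta[d][1,3]dioxol-4-one | CC1(C)O[C@@H]2C=CC(=O)[C@@H]2O1 | starting material
14 | lithium C4–C5 enolate of the saturated ketone derived from 13 | [Li+].[O-]C1=CC[C@H]2OC(C)(C)O[C@@H]12 | intermediate
15 | methyl 2-[(3aR,5S,6aR)-2,2-dimethyl-4-oxotetrahydro-3aH-cyclopenta[d][1,3]dioxol-5-yl]acetate | COC(=O)C[C@@H]1C[C@H]2OC(C)(C)O[C@H]2C1=O | intermediate
16 | methyl 2-[(3aS,4E,5S,6aR)-4-ethylidene-2,2-dimethyltetrahydro-3aH-cyclopenta[d][1,3]dioxol-5-yl]acetate | COC(=O)C[C@@H]1C[C@H]2OC(C)(C)O[C@H]2/C1=C/C | intermediate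
17 | 2-[(3aS,4E,5S,6aR)-4-ethylidene-2,2-dimethyltetrahydro-3aH-cyclopenta[d][1,3]dioxol-5-yl]acetic acid | OC(=O)C[C@@H]1C[C@H]2OC(C)(C)O[C@H]2/C1=C/C | intermediate
18 | bis-ester of the C1-inverted core diol with two acyl units of 17 | O=C(C[C@@H]3C[C@H]4OC(C)(C)O[C@H]4/C3=C/C)OC[C@@H]1[C@@H](C)[C@H](OC(=O)C[C@@H]5C[C@H]6OC(C)(C)O[C@H]6/C5=C/C)C[C@H]1C2COC(C)(C)OC2 | intermediate
19 | hexaol (18 without its three acetonides) | O=C(C[C@@H]3C[C@@H](O)[C@@H](O)/C3=C/C)OC[C@@H]1[C@@H](C)[C@H](OC(=O)C[C@@H]4C[C@@H](O)[C@@H](O)/C4=C/C)C[C@H]1C(CO)CO | intermediate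
20 | [(1S,2R,3R,5R)-5-(1,3-dihydroxypropan-2-yl)-3-{[(3S,4E)-4-formyl-3-(2-oxoethyl)hex-4-enoyl]oxy}-2-methylcyclopentyl]methyl (3S,4E)-4-formyl-3-(2-oxoethyl)hex-4-enoate | C/C=C(/C=O)[C@@H](CC=O)CC(=O)OC[C@@H]1[C@@H](C)[C@H](OC(=O)C[C@H](CC=O)/C(C=O)=C\C)C[C@H]1C(CO)CO | target

## Step count
Total steps: 11. Longest linear sequence: 9 (steps 1–7, 10, 11).

## Steps most likely to fail, with fallbacks

**Step 3 (cascade).**
- Risk: 4 can lose HNO2, can oligomerise or can undergo retro-Knoevenagel cleavage with the amine, and the second Michael addition may be slow or poorly selective.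
- Fallback: catalyst control is replaced by auxiliary control. The fallback sets out from 4.
- 4 is combined with commercial (S)-4-benzyl-3-[(E)-but-2-enoyl]-1,3-oxazolidin-2-one, MgBr2·OEt2 and Et3N in CH2Cl2.
- The chelated imide takes up the nitronate carbon anti to the benzyl group, which gives the same R methyl centre. The magnesium enolate then closes on the alkylidene malonate to give the N-acyl oxazolidinone cyclopentane F1.
- LiBH4 reduces the imide and both esters together, and the route is rejoined at 8.

**Step 9 (ethylidene geometry).**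
- Risk: the non-stabilised ylide may place CH3 mainly syn to the alkoxy-bearing carbon, which is the wrong isomer. Base-induced β-elimination of the acetonide is also possible.
- Fallback: the geometry is set thermodynamically at the enal stage instead of in the olefination. The fallback sets out from 16, isolated as its E/Z mixture without saponification.
- Aqueous HCl/THF gives the diol ester F2, and NaIO4 cleaves it to the dialdehyde methyl ester F3.
- F3 is equilibrated to the E-enal with catalytic pyrrolidinium acetate.
- HC(OMe)3/MeOH with catalytic PPTS gives the bis(dimethyl acetal) ester F4, and LiOH gives the bis-acetal acid F5.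
- Double Mitsunobu esterification of 12 with F5 gives the acetal-protected bis-ester F6.
- One aqueous HCl/THF hydrolysis removes all acetals and the dioxane, so the route is rejoined at 20.

**Step 10 (double Mitsunobu).**
- Risk: E2 elimination towards the methyl-bearing carbon, or incomplete reaction at the hindered secondary carbinol with an ordinary aliphatic acid.
- Fallback: the trans alcohol is made first and is then acylated with retention. The fallback sets out from 11.
- Reduction with SmI2/H2O/Et3N in THF proceeds by ketyl protonation towards the more stable alcohol and gives the trans diol F7.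
- F7 is esterified at both hydroxyls with 17 using EDC·HCl and DMAP in CH2Cl2, and the route is rejoined at 18.

## Further compounds
F1 | step 3 | dimethyl 2-[(1R,2S,3R,4R)-2-{[(4S)-4-benzyl-2-oxo-1,3-oxazolidin-3-yl]carbonyl}-3-methyl-4-nitrocyclopentyl]malonate | O=C([C@@H]1[C@@H](C)[C@H]([N+](=O)[O-])C[C@H]1C(C(=O)OC)C(=O)OC)N2C(=O)OC[C@@H]2Cc3ccccc3
F2 | step 9 | methyl 2-[(1S,3S,4R)-2-ethylidene-3,4-dihydroxycyclopentyl]acetate (E/Z mixture) | COC(=O)C[C@@H]1C[C@@H](O)[C@@H](O)C1=CC
F3 | step 9 | methyl (3S,4E)-4-formyl-3-(2-oxoethyl)hex-4-enoate | C/C=C(/C=O)[C@@H](CC=O)CC(=O)OC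
F4 | step 9 | methyl (3S,4E)-4-(dimethoxymethyl)-3-(2,2-dimethoxyethyl)hex-4-enoate | C/C=C(/C(OC)OC)[C@@H](CC(OC)OC)CC(=O)OC
F5 | step 9 | (3S,4E)-4-(dimethoxymethyl)-3-(2,2-dimethoxyethyl)hex-4-enoic acid | C/C=C(/C(OC)OC)[C@@H](CC(OC)OC)CC(=O)O
F6 | step 9 | bis-ester of the C1-inverted core diol with two acyl units of F5 | C/C=C(/C(OC)OC)[C@@H](CC(OC)OC)CC(=O)OC[C@@H]1[C@@H](C)[C@H](OC(=O)C[C@H](CC(OC)OC)/C(C(OC)OC)=C\C)C[C@H]1C2COC(C)(C)OC2
F7 | step 10 | (1R,2R,3S,4R)-4-(2,2-dimethyl-1,3-dioxan-5-yl)-3-(hydroxymethyl)-2-methylcyclopentan-1-ol | OC[C@@H]1[C@@H](C)[C@H](O)C[C@H]1C2COC(C)(C)OC2
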